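**Strategy.** All three drimane units come from one protected 15-hydroxyalbicanol, and each ether-linked isocitrate from a copper-catalysed Mukaiyama–Michael addition. The drimane rests on disconnecting ring A at C2–C3 and ring B at C5–C10 and C8–C9, which leads back to an acyclic tetraene ester in which C11 and C12, the vicinal one-carbon branches on C9 and C8, are tied as an ester. In one operation ring-closing metathesis joins C2 to C3 in a 13-membered lactone, and its transannular Diels–Alder reaction then forms C5–C10 and C8–C9, so that rings A and B and a temporary γ-lactone arise together with C5, C9 and C10 set.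

Key step: step 9

Remark on numbering: drimane numbering is used for every sesquiterpene unit (ring A = C1–C5 and C10; ring B = C5–C10; C11 on C9; C12 on C8; C15 = the oxygenated 4α carbon). In the isocitrate, C2 is the ether carbon with ester carbon C1, C3 the central carbon with carboxyl C6, and C4–C5 the CH2–carboxyl arm.

Assumption: in step 16 the (S,S) ligand is taken to expose the face of the fumaroyl imide that gives 3S, and the Z ketene acetal to give the 2,3-syn (threo) adduct; if the facial sense is opposite, the (R,R) ligand is used with everything else unchanged.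

Step 1
Reactants: 1 (2E)-3-methylpent-2-en-4-yn-1-ol
Product: 2 (2E)-3-methylpenta-2,4-dien-1-ol
Conditions: H2 (1 atm), Pd/CaCO3 poisoned with Pb(OAc)2, quinoline, hexane/EtOAc, 0 °C
Reagents that add atoms: none
Why: Lindlar semi-hydrogenation should stop at the alkene and turn the ethynyl group into the vinyl group that later becomes C3; no stereocentre is formed.

Step 2
Reactants: 2 (2E)-3-methylpenta-2,4-dien-1-ol
Product: 3 [(2S,3S)-3-ethenyl-3-methyloxiran-2-yl]methanol
Conditions: Ti(OiPr)4, L-(+)-diethyl tartrate, t-BuOOH, 4 Å molecular sieves, CH2Cl2, −20 °C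
Reagents that add atoms: tert-butyl hydroperoxide, CC(C)(C)OO
Why: Sharpless asymmetric epoxidation is directed by the hydroxyl to the 2,3-alkene only, and the L-(+)-tartrate complex should deliver oxygen to the face that gives the (2S,3S) epoxide.

Step 3
Reactants: 3 epoxy alcohol
Product: 4 tert-butyl{[(2S,3S)-3-ethenyl-3-methyloxiran-2-yl]methoxy}diphenylsilane
Conditions: t-BuPh2SiCl, imidazole, DMF, 23 °C
Reagents that add atoms: tert-butyl(chloro)diphenylsilane, CC(C)(C)[Si](Cl)(c1ccccc1)c1ccccc1
Why: Standard silylation of the primary alcohol installs the group that later protects O15 and migrates in step 4.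

Step 4
Reactants: 4 epoxy silyl ether
Product: 5 (2S)-2-({[tert-butyl(diphenyl)silyl]oxy}methyl)-2-methylbut-3-enal
Conditions: MeAl(OC6H2-4-Br-2,6-tBu2)2, CH2Cl2, −78 °C
Reagents that add atoms: none
Why: Lewis-acid-promoted semipinacol-type rearrangement of the 2,3-epoxy silyl ether opens the tertiary allylic C–O bond and the silyloxymethyl group migrates anti to the leaving oxygen, so the quaternary centre (the future C4) forms with inversion as the S aldehyde.

Step 5
Reactants: 5 (2S)-aldehyde
Product: 6 ethyl (2E,4E,6R)-6-({[tert-butyl(diphenyl)silyl]oxy}methyl)-6-methylocta-2,4,7-trienoate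
Conditions: (EtO)2P(O)CH2CH=CHCO2Et, LiN(SiMe3)2, THF, −78 to 0 °C
Reagents that add atoms: ethyl (2E)-4-(diethoxyphosphoryl)but-2-enoate, CCOC(=O)/C=C/CP(=O)(OCC)OCC
Why: Vinylogous Horner–Wadsworth–Emmons olefination of the non-enolisable aldehyde should give the E,E diene (C5=C6–C7=C8 with C12 as the ester carbon).

Step 6
Reactants: 6 dienoate
Product: 7 (2E,4E,6R)-6-({[tert-butyl(diphenyl)silyl]oxy}methyl)-6-methylocta-2,4,7-trien-1-ol
Conditions: iBu2AlH, CH2Cl2, −78 °C
Reagents that add atoms: none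
Why: 1,2-Reduction of the conjugated ester by the aluminium hydride gives the dienyl alcohol without touching the alkenes or the silyl ether.

Step 7
Reactants: 8 pent-1-en-4-yne
Product: 10 (2E)-3-methylhexa-2,5-dienoic acid, via alkenylalane 9 (not isolated)
Conditions: Me3Al, Cp2ZrCl2 (cat.), CH2Cl2, 23 °C; then n-BuLi, THF, −78 °C; CO2; aq. HCl
Reagents that add atoms: trimethylaluminium, C[Al](C)C; carbon dioxide, O=C=O
Why: Negishi zirconium-catalysed carboalumination adds methyl and aluminium syn across the alkyne, which fixes the E geometry, and the alanate is carboxylated with retention.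

Step 8
Reactants: 7 dienol; 10 (2E)-3-methylhexa-2,5-dienoic acid
Product: 11 (2E,4E,6R)-6-({[tert-butyl(diphenyl)silyl]oxy}methyl)-6-methylocta-2,4,7-trien-1-yl (2E)-3-methylhexa-2,5-dienoate
Conditions: DCC, DMAP (cat.), CH2Cl2, 0 °C
Reagents that add atoms: none
Why: Steglich esterification at low temperature should join O12 to C11 without moving the skipped diene into conjugation.

Step 9
Reactants: 11 tetraene ester
Product: 13 γ-lactone of 15-(tert-butyldiphenylsilyloxy)-12-hydroxydrima-2,6-dien-11-oic acid (5α,8α,9α-H), via macrolactone 12 (not isolated)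
Conditions: second-generation Hoveyda–Grubbs catalyst (10 mol %), 1,4-benzoquinone (20 mol %), toluene (0.001 M), 80 °C, then 110 °C
Reagents that add atoms: none
Why: The ruthenium alkylidene formed at the unhindered allyl terminus of 11 closes the 13-membered lactone 12 by ring-closing metathesis (macrocyclisation; new C2=C3 bond), and secondary metathesis should equilibrate its E and Z isomers so that the Z isomer, the only one that can fold for cycloaddition, is drained. Lactone 12 then undergoes a transannular Diels–Alder reaction, the closest known type being macrocyclisation followed by transannular [4+2] cycloaddition: the C5=C6–C7=C8 diene adds to the C9=C10 enoate and forms C5–C10 and C8–C9. This closes ring A (six-membered, over the C1–C4 bridge), ring B (the cyclohexene of the cycloaddition) and the γ-lactone (five-membered, over the C12–O–C11 bridge) at the same time. The E,E diene puts C4 and C12 cis and the E enoate puts C1 and C11 trans on ring B, so the folding with the ester carbonyl endo, which also avoids a trans-fused γ-lactone, gives the trans A/B fusion (H5 α, 10-methyl β) and β C11 on C9, while C8 is only temporary. The diene face is selected by the preset quaternary C4, whose bulky silyloxymethyl group should take the equatorial site and whose methyl the axial site of the chair-like C1–C4 bridge. The step needs ring closure to outrun oligomerisation and the allyl group to initiate before the diene, which high dilution, the two fully substituted turn atoms C4 and C10 and the low reactivity of internal conjugated alkenes toward the carbene should secure.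

Step 10
Reactants: 13 tricyclic diene lactone
Product: 14 γ-lactone of 15-(tert-butyldiphenylsilyloxy)-12-hydroxydriman-11-oic acid (5α,8α,9α-H)
Conditions: H2 (3 atm), Pd/C, EtOAc, 23 °C
Reagents that add atoms: none
Why: Catalytic hydrogenation saturates both disubstituted ring alkenes (C2=C3 and C6=C7), which creates no stereocentre because all four carbons become CH2.

Step 11
Reactants: 14 saturated lactone
Product: 15 15-(tert-butyldiphenylsilyloxy)-12-(phenylselanyl)driman-11-oic acid (8α,9α-H)
Conditions: PhSeSePh, NaBH4, DMF, 120 °C; then aq. HCl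
Reagents that add atoms: diphenyl diselenide, c1ccc(cc1)[Se][Se]c1ccccc1
Why: The soft selenolate opens the γ-lactone by SN2 attack at the primary alkyl carbon C12, which cleaves the temporary C12–O bond and frees the C11 carboxylic acid.

Step 12
Reactants: 15 seleno acid
Product: 16 15-(tert-butyldiphenylsilyloxy)drim-8(12)-en-11-oic acid (9α-H)
Conditions: H2O2 (30 %), pyridine, THF, 0 to 23 °C
Reagents that add atoms: none
Why: Oxidation to the selenoxide and syn elimination can only use H8, the single β-hydrogen, so the exocyclic C8=C12 methylene forms regiospecifically.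

Step 13
Reactants: 16 exomethylene acid
Product: 17 15-(tert-butyldiphenylsilyloxy)drim-8(12)-en-11-ol (15-O-silyl 15-hydroxyalbicanol)
Conditions: LiAlH4, THF, 0 to 23 °C
Reagents that add atoms: none
Why: Hydride reduction of the acid gives the C11 primary alcohol and leaves the alkene, the silyl ether and the equatorial C9 configuration untouched.

Step 14
Reactants: 18 (2E)-4-tert-butoxy-4-oxobut-2-enoic acid (mono-tert-butyl fumarate); 19 1,3-oxazolidin-2-one
Product: 20 tert-butyl (2E)-4-oxo-4-(2-oxo-1,3-oxazolidin-3-yl)but-2-enoate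
Conditions: DCC, DMAP (cat.), CH2Cl2, 0 to 23 °C
Reagents that add atoms: none
Why: Carbodiimide N-acylation of the oxazolidinone gives the two-point-binding fumaroyl imide needed for the catalysed conjugate addition.

Step 15
Reactants: 17 monomer alcohol
Product: 21 methyl {[15-(tert-butyldiphenylsilyloxy)drim-8(12)-en-11-yl]oxy}acetate
Conditions: N2CHCO2Me (slow addition), Rh2(OAc)4 (1 mol %), CH2Cl2, 23 °C
Reagents that add atoms: methyl diazoacetate, COC(=O)C=[N+]=[N-]
Why: Dirhodium carbenoid O–H insertion etherifies the hindered C11 hydroxyl under neutral conditions and should be much faster than cyclopropanation of the hindered exocyclic alkene.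

Step 16
Reactants: 21 glycolate ether; 20 fumaroyl imide
Product: 23 methyl (2R,3S)-3-(tert-butoxycarbonyl)-5-oxo-5-(2-oxo-1,3-oxazolidin-3-yl)-2-{[15-(tert-butyldiphenylsilyloxy)drim-8(12)-en-11-yl]oxy}pentanoate, via ketene silyl acetal 22 (not isolated)
Conditions: LiN(iPr)2, Me3SiCl, THF, −78 °C; then 20, Cu(SbF6)2 with (S,S)-2,2'-(propane-2,2-diyl)bis(4-tert-butyl-4,5-dihydrooxazole) (10 mol %), CH2Cl2, −78 °C; aq. HCl work-up
Reagents that add atoms: chlorotrimethylsilane, C[Si](C)(C)Cl (present only in intermediate 22)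
Why: In this Mukaiyama–Michael addition the copper-bound imide directs the chelation-derived Z ketene acetal to the carbon next to the tert-butyl ester, the bis(oxazoline) ligand shields one face and sets 3S, and the open antiperiplanar transition state should give the 2,3-syn relation and so 2R.

Step 17
Reactants: 23 imide
Product: 24 2-tert-butyl 1,3-dimethyl (1R,2S)-1-{[15-(tert-butyldiphenylsilyloxy)drim-8(12)-en-11-yl]oxy}propane-1,2,3-tricarboxylate
Conditions: MeMgBr, MeOH, THF, 0 °C
Reagents that add atoms: methanol, CO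
Why: Bromomagnesium methoxide cleaves only the activated exocyclic imide carbonyl, which turns C5 into the methyl ester of the terminal isocitrate without epimerising C3.

Step 18
Reactants: 24 triester
Product: 25 2-tert-butyl 1,3-dimethyl (1R,2S)-1-{[15-hydroxydrim-8(12)-en-11-yl]oxy}propane-1,2,3-tricarboxylate
Conditions: HF·pyridine, pyridine, THF, 0 to 23 °C
Reagents that add atoms: none
Why: Buffered fluoride removes the silyl ether and frees the C15 hydroxyl while the esters and the exocyclic alkene stay intact.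

Step 19
Reactants: 23 imide
Product: 26 2-tert-butyl 1-methyl 3-prop-2-en-1-yl (1R,2S)-1-{[15-(tert-butyldiphenylsilyloxy)drim-8(12)-en-11-yl]oxy}propane-1,2,3-tricarboxylate
Conditions: MeMgBr, CH2=CHCH2OH, THF, 0 °C
Reagents that add atoms: prop-2-en-1-ol, C=CCO
Why: The same imide alcoholysis with bromomagnesium allyloxide gives the C5 allyl ester that masks the later free CH2CO2H groups.

Step 20
Reactants: 26 allyl triester
Product: 27 2-tert-butyl 1-methyl 3-prop-2-en-1-yl (1R,2S)-1-{[15-hydroxydrim-8(12)-en-11-yl]oxy}propane-1,2,3-tricarboxylate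
Conditions: HF·pyridine, pyridine, THF, 0 to 23 °C
Reagents that add atoms: none
Why: Desilylation as in step 18 frees the C15 hydroxyl of the future middle unit.

Step 21
Reactants: 26 allyl triester
Product: 28 acid corresponding to 26 with the central carboxyl (C6) free and O15 still silylated
Conditions: Me3SiOTf, 2,6-lutidine, CH2Cl2, 0 °C; then H2O
Reagents that add atoms: none
Why: Silyl triflate converts the tert-butyl ester into a silyl ester by loss of the tert-butyl cation under buffered conditions that spare the allyl and methyl esters, the silyl ether and the alkene.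

Step 22
Reactants: 28 acid (future unit C with its isocitrate); 27 alcohol (future unit B)
Product: 29 dimer in which C6 of 28 is esterified with O15 of 27
Conditions: 2,4,6-Cl3C6H2COCl, Et3N, DMAP, toluene, 23 °C
Reagents that add atoms: none
Why: Yamaguchi esterification is the standard way to acylate a neopentyl primary alcohol with an α-branched acid and should form the C15–O–C6 ester with C3 unchanged.

Step 23
Reactants: 29 dimer
Product: 30 dimer acid (central carboxyl of the isocitrate on unit B free)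
Conditions: Me3SiOTf, 2,6-lutidine, CH2Cl2, 0 °C; then H2O
Reagents that add atoms: none
Why: The single tert-butyl ester is cleaved as in step 21.

Step 24
Reactants: 30 dimer acid; 25 alcohol (future unit A)
Product: 31 fully protected trimer (O15 silyl on unit C; two allyl esters; one tert-butyl ester)
Conditions: 2,4,6-Cl3C6H2COCl, Et3N, DMAP, toluene, 23 °C
Reagents that add atoms: none
Why: A second Yamaguchi esterification joins C6 of the middle isocitrate to O15 of unit A.

Step 25
Reactants: 31 protected trimer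
Product: 32 diacid (both CH2CO2H groups free)
Conditions: Pd(PPh3)4 (5 mol %), morpholine, THF, 23 °C
Reagents that add atoms: none
Why: Tsuji–Trost deallylation, in which zerovalent palladium ionises the allyl esters and morpholine traps the π-allyl complexes, frees both acids under neutral conditions.

Step 26
Reactants: 32 diacid
Product: 33 triacid still silylated at O15 of unit C
Conditions: Me3SiOTf, 2,6-lutidine, CH2Cl2, 0 °C; then H2O
Reagents that add atoms: none
Why: The last tert-butyl ester (C6 of the terminal isocitrate) is cleaved as in step 21, the free acids being silylated only transiently.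

Step 27
Reactants: 33 triacid
Product: 34 target
Conditions: HF·pyridine, pyridine, THF, 0 to 23 °C
Reagents that add atoms: none
Why: Buffered fluoride removes the remaining silyl ether from O15 of unit C without affecting the methyl esters, the inter-unit esters or the three exocyclic alkenes.

**Compound list**

1 | (2E)-3-methylpent-2-en-4-yn-1-ol | C#C/C(C)=C/CO | starting material
2 | (2E)-3-methylpenta-2,4-dien-1-ol | C=C/C(C)=C/CO | intermediate
3 | [(2S,3S)-3-ethenyl-3-methyloxiran-2-yl]methanol | OC[C@@H]1O[C@@]1(C)C=C | intermediate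
4 | tert-butyl{[(2S,3S)-3-ethenyl-3-methyloxiran-2-yl]methoxy}diphenylsilane | CC(C)(C)[Si](c1ccccc1)(c1ccccc1)OC[C@@H]1O[C@@]1(C)C=C | intermediate
5 | (2S)-2-({[tert-butyl(diphenyl)silyl]oxy}methyl)-2-methylbut-3-enal | O=C[C@](C)(CO[Si](c1ccccc1)(c1ccccc1)C(C)(C)C)C=C | intermediate
6 | ethyl (2E,4E,6R)-6-({[tert-butyl(diphenyl)silyl]oxy}methyl)-6-methylocta-2,4,7-trienoate | CCOC(=O)/C=C/C=C/[C@](C)(CO[Si](c1ccccc1)(c1ccccc1)C(C)(C)C)C=C | intermediate
7 | (2E,4E,6R)-6-({[tert-butyl(diphenyl)silyl]oxy}methyl)-6-methylocta-2,4,7-trien-1-ol | OC/C=C/C=C/[C@](C)(CO[Si](c1ccccc1)(c1ccccc1)C(C)(C)C)C=C | intermediate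
8 | pent-1-en-4-yne | C=CCC#C | starting material
9 | dimethyl[(1E)-2-methylpenta-1,4-dien-1-yl]alumane | C=CC/C(C)=C/[Al](C)C | intermediate
10 | (2E)-3-methylhexa-2,5-dienoic acid | C=CC/C(C)=C/C(=O)O | intermediate
11 | (2E,4E,6R)-6-({[tert-butyl(diphenyl)silyl]oxy}methyl)-6-methylocta-2,4,7-trien-1-yl (2E)-3-methylhexa-2,5-dienoate | C=CC/C(C)=C/C(=O)OC/C=C/C=C/[C@](C)(CO[Si](c1ccccc1)(c1ccccc1)C(C)(C)C)C=C | intermediate
12 | (3E,6Z,9E,11E)-8-({[tert-butyl(diphenyl)silyl]oxy}methyl)-4,8-dimethyl-1-oxacyclotrideca-3,6,9,11-tetraen-2-one (quaternary centre as in 11) | O=C1OC/C=C/C=C/[C@](C)(CO[Si](c2ccccc2)(c2ccccc2)C(C)(C)C)/C=C\C/C(C)=C/1 | intermediate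
13 | γ-lactone of 15-(tert-butyldiphenylsilyloxy)-12-hydroxydrima-2,6-dien-11-oic acid (5α,8α,9α-H; 4β- and 10β-methyl; 4α-CH2OSi) | O=C1OC[C@H]2C=C[C@H]3[C@](C)(CO[Si](c4ccccc4)(c4ccccc4)C(C)(C)C)C=CC[C@]3(C)[C@@H]12 | intermediate
14 | γ-lactone of 15-(tert-butyldiphenylsilyloxy)-12-hydroxydriman-11-oic acid (5α,8α,9α-H) | O=C1OC[C@H]2CC[C@H]3[C@](C)(CO[Si](c4ccccc4)(c4ccccc4)C(C)(C)C)CCC[C@]3(C)[C@@H]12 | intermediate
15 | 15-(tert-butyldiphenylsilyloxy)-12-(phenylselanyl)driman-11-oic acid (8α,9α-H) | OC(=O)[C@H]1[C@@H](C[Se]c2ccccc2)CC[C@H]2[C@](C)(CO[Si](c3ccccc3)(c3ccccc3)C(C)(C)C)CCC[C@]12C | intermediate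
16 | 15-(tert-butyldiphenylsilyloxy)drim-8(12)-en-11-oic acid (9α-H) | OC(=O)[C@H]1C(=C)CC[C@H]2[C@](C)(CO[Si](c3ccccc3)(c3ccccc3)C(C)(C)C)CCC[C@]12C | intermediate
17 | 15-(tert-butyldiphenylsilyloxy)drim-8(12)-en-11-ol | OC[C@H]1C(=C)CC[C@H]2[C@](C)(CO[Si](c3ccccc3)(c3ccccc3)C(C)(C)C)CCC[C@]12C | intermediate
18 | (2E)-4-tert-butoxy-4-oxobut-2-enoic acid | CC(C)(C)OC(=O)/C=C/C(=O)O | starting material
19 | 1,3-oxazolidin-2-one | O=C1NCCO1 | starting material
20 | tert-butyl (2E)-4-oxo-4-(2-oxo-1,3-oxazolidin-3-yl)but-2-enoate | CC(C)(C)OC(=O)/C=C/C(=O)N1CCOC1=O | intermediate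
21 | methyl {[15-(tert-butyldiphenylsilyloxy)drim-8(12)-en-11-yl]oxy}acetate | COC(=O)COC[C@H]1C(=C)CC[C@H]2[C@](C)(CO[Si](c3ccccc3)(c3ccccc3)C(C)(C)C)CCC[C@]12C | intermediate
22 | (Z)-ketene methyl trimethylsilyl acetal of 21 (drimanyloxy cis to OSiMe3) | CO/C(O[Si](C)(C)C)=C/OC[C@H]1C(=C)CC[C@H]2[C@](C)(CO[Si](c3ccccc3)(c3ccccc3)C(C)(C)C)CCC[C@]12C | intermediate
23 | methyl (2R,3S)-3-(tert-butoxycarbonyl)-5-oxo-5-(2-oxo-1,3-oxazolidin-3-yl)-2-{[15-(tert-butyldiphenylsilyloxy)drim-8(12)-en-11-yl]oxy}pentanoate | CC(C)(C)OC(=O)[C@@H](CC(=O)N1CCOC1=O)[C@@H](OC[C@H]3C(=C)CC[C@H]4[C@](C)(CO[Si](c5ccccc5)(c5ccccc5)C(C)(C)C)CCC[C@]34C)C(=O)OC | intermediate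
24 | 2-tert-butyl 1,3-dimethyl (1R,2S)-1-{[15-(tert-butyldiphenylsilyloxy)drim-8(12)-en-11-yl]oxy}propane-1,2,3-tricarboxylate | CC(C)(C)OC(=O)[C@@H](CC(=O)OC)[C@@H](OC[C@H]3C(=C)CC[C@H]4[C@](C)(CO[Si](c5ccccc5)(c5ccccc5)C(C)(C)C)CCC[C@]34C)C(=O)OC | intermediate
25 | 2-tert-butyl 1,3-dimethyl (1R,2S)-1-{[15-hydroxydrim-8(12)-en-11-yl]oxy}propane-1,2,3-tricarboxylate | CC(C)(C)OC(=O)[C@@H](CC(=O)OC)[C@@H](OC[C@H]3C(=C)CC[C@H]4[C@](C)(CO)CCC[C@]34C)C(=O)OC | intermediate
26 | 2-tert-butyl 1-methyl 3-prop-2-en-1-yl (1R,2S)-1-{[15-(tert-butyldiphenylsilyloxy)drim-8(12)-en-11-yl]oxy}propane-1,2,3-tricarboxylate | CC(C)(C)OC(=O)[C@@H](CC(=O)OCC=C)[C@@H](OC[C@H]3C(=C)CC[C@H]4[C@](C)(CO[Si](c5ccccc5)(c5ccccc5)C(C)(C)C)CCC[C@]34C)C(=O)OC | intermediate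
27 | 2-tert-butyl 1-methyl 3-prop-2-en-1-yl (1R,2S)-1-{[15-hydroxydrim-8(12)-en-11-yl]oxy}propane-1,2,3-tricarboxylate | CC(C)(C)OC(=O)[C@@H](CC(=O)OCC=C)[C@@H](OC[C@H]3C(=C)CC[C@H]4[C@](C)(CO)CCC[C@]34C)C(=O)OC | intermediate
28 | acid of 26: central (C6) carboxyl free; C1 methyl ester; C5 allyl ester; O15 silylated | OC(=O)[C@@H](CC(=O)OCC=C)[C@@H](OC[C@H]3C(=C)CC[C@H]4[C@](C)(CO[Si](c5ccccc5)(c5ccccc5)C(C)(C)C)CCC[C@]34C)C(=O)OC | intermediate
29 | dimer: C6 of 28 esterified with O15 of 27 | CC(C)(C)OC(=O)[C@@H](CC(=O)OCC=C)[C@@H](OC[C@H]3C(=C)CC[C@H]4[C@](C)(COC(=O)[C@@H](CC(=O)OCC=C)[C@@H](OC[C@H]5C(=C)CC[C@H]6[C@](C)(CO[Si](c7ccccc7)(c7ccccc7)C(C)(C)C)CCC[C@]56C)C(=O)OC)CCC[C@]34C)C(=O)OC | intermediate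
30 | dimer acid: 29 with the tert-butyl ester cleaved | OC(=O)[C@@H](CC(=O)OCC=C)[C@@H](OC[C@H]3C(=C)CC[C@H]4[C@](C)(COC(=O)[C@@H](CC(=O)OCC=C)[C@@H](OC[C@H]5C(=C)CC[C@H]6[C@](C)(CO[Si](c7ccccc7)(c7ccccc7)C(C)(C)C)CCC[C@]56C)C(=O)OC)CCC[C@]34C)C(=O)OC | intermediate
31 | protected trimer: C6 of 30 esterified with O15 of 25 | C=C1CC[C@H]2[C@](C)(COC(=O)[C@@H](CC(=O)OCC=C)[C@@H](OC[C@H]3C(=C)CC[C@H]4[C@](C)(COC(=O)[C@@H](CC(=O)OCC=C)[C@@H](OC[C@H]5C(=C)CC[C@H]6[C@](C)(CO[Si](c7ccccc7)(c7ccccc7)C(C)(C)C)CCC[C@]56C)C(=O)OC)CCC[C@]34C)C(=O)OC)CCC[C@]2(C)[C@H]1CO[C@@H](C(=O)OC)[C@H](CC(=O)OC)C(=O)OC(C)(C)C | intermediate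
32 | trimer with both CH2CO2H groups free (tert-butyl ester and O15 silyl ether retained) | C=C1CC[C@H]2[C@](C)(COC(=O)[C@@H](CC(=O)O)[C@@H](OC[C@H]3C(=C)CC[C@H]4[C@](C)(COC(=O)[C@@H](CC(=O)O)[C@@H](OC[C@H]5C(=C)CC[C@H]6[C@](C)(CO[Si](c7ccccc7)(c7ccccc7)C(C)(C)C)CCC[C@]56C)C(=O)OC)CCC[C@]34C)C(=O)OC)CCC[C@]2(C)[C@H]1CO[C@@H](C(=O)OC)[C@H](CC(=O)OC)C(=O)OC(C)(C)C | intermediate
33 | trimer triacid with O15 of unit C still silylated | C=C1CC[C@H]2[C@](C)(COC(=O)[C@@H](CC(=O)O)[C@@H](OC[C@H]3C(=C)CC[C@H]4[C@](C)(COC(=O)[C@@H](CC(=O)O)[C@@H](OC[C@H]5C(=C)CC[C@H]6[C@](C)(CO[Si](c7ccccc7)(c7ccccc7)C(C)(C)C)CCC[C@]56C)C(=O)OC)CCC[C@]34C)C(=O)OC)CCC[C@]2(C)[C@H]1CO[C@@H](C(=O)OC)[C@H](CC(=O)OC)C(=O)O | intermediate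
34 | target | C=C1CC[C@H]2[C@](C)(COC(=O)[C@@H](CC(=O)O)[C@@H](OC[C@H]3C(=C)CC[C@H]4[C@](C)(COC(=O)[C@@H](CC(=O)O)[C@@H](OC[C@H]5C(=C)CC[C@H]6[C@](C)(CO)CCC[C@]56C)C(=O)OC)CCC[C@]34C)C(=O)OC)CCC[C@]2(C)[C@H]1CO[C@@H](C(=O)OC)[C@H](CC(=O)OC)C(=O)O | target

**Step count and risks**

Total steps: 27. Longest linear sequence: 22 steps (1–6, 8–13, 15, 16, 19, 21–27).

The three steps most likely to fail:

1. Step 9. Intermolecular metathesis (oligomerisation) may outrun closure of the 13-membered ring, or the E-configured macrolactone may fail to isomerise, so that the transannular cycloaddition never starts. The fallback sets out from 11 and reverses the order of events. Heating 11 without catalyst (1,2-dichlorobenzene, 2,6-di-tert-butyl-4-methylphenol, 180 °C) should give, by an ester-tethered intramolecular Diels–Alder reaction through the carbonyl-endo transition state, the cis-fused bicyclic lactone carrying the vinyl and allyl groups F1. Ring-closing metathesis of these two groups (second-generation Grubbs catalyst, CH2Cl2, 40 °C) then closes ring A as an ordinary six-membered ring and comes back to the route at 13. In this order the facial control by C4 is expected to be weaker, so a diastereomer separation may be needed.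

2. Step 16. The copper-catalysed addition may show poor facial selectivity, or be outrun by uncatalysed addition or by protodesilylation of the ketene acetal. The fallback sets out from 18 and 22 and replaces catalyst control by auxiliary control. Acid 18 is coupled (DCC, DMAP) with (4S)-4-benzyl-1,3-oxazolidin-2-one to give tert-butyl (2E)-4-[(4S)-4-benzyl-2-oxo-1,3-oxazolidin-3-yl]-4-oxobut-2-enoate F2 (or its enantiomer if the sense of induction requires). TiCl4-promoted Mukaiyama–Michael addition of 22 at −78 °C should give the benzyl-oxazolidinone adduct F3. Alcoholysis with bromomagnesium methoxide or allyloxide as in steps 17 and 19 comes back to the route at 24 and 26.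

3. Step 22 (the same applies to step 24). Acylation of the neopentyl C15 hydroxyl may be slow, which would let the activated acid epimerise at C3 or lose the C2 alkoxy group by β-elimination. The fallback sets out from 20 and 27 and forms the C15–O–C6 ester before the isocitrate stereocentres exist. CF3CO2H cleaves the tert-butyl ester of 20 to (2E)-4-oxo-4-(2-oxo-1,3-oxazolidin-3-yl)but-2-enoic acid F4. Steglich esterification of F4 with the C15 hydroxyl of 27 gives the fumaroyl imide ester F5. Mukaiyama–Michael addition of 22 under the catalyst of step 16 gives the dimeric imide F6. Alcoholysis with bromomagnesium allyloxide then comes back to the route at 29.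

Further compounds

F1 | step 9 | cis-fused γ-lactone from the intramolecular Diels–Alder reaction of 11 (ring B cyclohexene with 4-substituted C5 side chain bearing vinyl and 10-allyl) | O=C1OC[C@H]2C=C[C@@H]([C@](C)(CO[Si](c3ccccc3)(c3ccccc3)C(C)(C)C)C=C)[C@](C)(CC=C)[C@@H]12
F2 | step 16 | tert-butyl (2E)-4-[(4S)-4-benzyl-2-oxo-1,3-oxazolidin-3-yl]-4-oxobut-2-enoate | CC(C)(C)OC(=O)/C=C/C(=O)N1[C@@H](Cc2ccccc2)COC1=O
F3 | step 16 | analogue of 23 carrying the (4S)-4-benzyl-oxazolidinone | CC(C)(C)OC(=O)[C@@H](CC(=O)N1[C@@H](Cc2ccccc2)COC1=O)[C@@H](OC[C@H]3C(=C)CC[C@H]4[C@](C)(CO[Si](c5ccccc5)(c5ccccc5)C(C)(C)C)CCC[C@]34C)C(=O)OC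
F4 | step 22 | (2E)-4-oxo-4-(2-oxo-1,3-oxazolidin-3-yl)but-2-enoic acid | OC(=O)/C=C/C(=O)N1CCOC1=O
F5 | step 22 | 27 acylated at O15 by F4 | CC(C)(C)OC(=O)[C@@H](CC(=O)OCC=C)[C@@H](OC[C@H]3C(=C)CC[C@H]4[C@](C)(COC(=O)/C=C/C(=O)N1CCOC1=O)CCC[C@]34C)C(=O)OC
F6 | step 22 | dimeric imide: analogue of 29 with the oxazolidinone imide in place of the allyl ester on the isocitrate of unit C | CC(C)(C)OC(=O)[C@@H](CC(=O)OCC=C)[C@@H](OC[C@H]3C(=C)CC[C@H]4[C@](C)(COC(=O)[C@@H](CC(=O)N1CCOC1=O)[C@@H](OC[C@H]5C(=C)CC[C@H]6[C@](C)(CO[Si](c7ccccc7)(c7ccccc7)C(C)(C)C)CCC[C@]56C)C(=O)OC)CCC[C@]34C)C(=O)OC
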